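If the rate in a stirred flask is proportional to the starting material present and to a catalyst whose active share runs the same course at any charge, then at equal dosing time the exponent, the log of the whole charge over the part not yet product, scales with the catalyst charge and ignores the charge of starting material.

| setting | delta | epsilon | zeta | flask |
|---|---|---|---|---|
| starting material | 0.28 M (fed, over 80 min) | 0.44 M (fed, over 80 min) | 0.20 M (fed, over 80 min) | 0.20 M (fed, over 80 min) |
| free catalyst | 30 mM | 30 mM | 15 mM | 30 mM |
| remark | run made earlier; the fed solution adds 1.0 times the starting volume | run made earlier; the fed solution adds 1.0 times the starting volume | run made earlier; the fed solution adds 1.0 times the starting volume | the fed solution adds 1.0 times the starting volume |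
| time |  |  |  | 8.0 h |

| run | time / h | product / % | starting material / % |
|---|---|---|---|
| delta | 2.00 | 8.6 | 89.2 |
| delta | 4.00 | 16.9 | 82.7 |
| delta | 6.00 | 22.5 | 78.1 |
| delta | 8.00 | 25.1 | 74.0 |
| delta | 10.0 | 28.7 | 70.6 |
| epsilon | 0.833 | 2.3 | 59.0 |
| epsilon | 2.50 | 10.2 | 88.6 |
| epsilon | 4.00 | 15.4 | 84.3 |
| epsilon | 6.00 | 20.5 | 79.1 |
| epsilon | 10.0 | 28.4 | 72.1 |
| zeta | 0.833 | 1.4 | 60.4 |
| zeta | 2.50 | 6.7 | 93.7 |
| zeta | 4.00 | 8.4 | 90.7 |
| zeta | 6.00 | 11.7 | 87.5 |
| zeta | 10.0 | 15.7 | 84.7 |

(scatter of a reading: 0.5 percentage points)

- amount of product in percent of the starting material charged, at 1.5 h, 4.0 h and 8.0 h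

The runs show this dependence on the charges, but no constant rate: delta's exponent is 0.185 at 4.00 h and 0.289 at 8.00 h, so it does not grow in step with time. At 10.0 h, delta and epsilon, charged with 0.28 M and 0.44 M, read 28.7% and 28.4% of product. Zeta, with half their catalyst, reads 15.7%, an exponent half of delta's.

So I carry one reading from delta at 4.00 h, 6.17 M⁻¹: the depth per catalyst, which is that exponent divided by the c(free catalyst) charged. The flask has delta's catalyst, so 6.17 M⁻¹ on its 30 mM gives me 16.9% at 4.0 h, and for 8.0 h I take delta's reading of 25.1%. A straight line from zero to delta's 2.00 h reading gives me 6.45% at 1.5 h.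

The forecast, a little apart from these, says 6.2%, 16.8% and 26%, on the ground that “Halving the catalyst in zeta about halves the conversion”.

The flask gives 6.56%, 17.2% and 25.7%.

    free catalyst ⇌ dormant form (K = 5.90, k = 0.00670 min⁻¹)
    catalyst intermediate → free catalyst + product (k = 0.0600 min⁻¹)
    starting material + free catalyst ⇌ catalyst intermediate (K = 4.80 M⁻¹, k = 0.280 M⁻¹ min⁻¹)

The flask's 4.0 h value is a depth per catalyst of 6.29 M⁻¹, against the 6.17 M⁻¹ carried from delta, and that 6.17 M⁻¹ on zeta's 15 mM gives 8.84% where zeta read 8.4% at 4.00 h. In the flask, half of the loss of free catalyst to dormant form up to 8.0 h is done by 1.53 h, earlier than the same mark for the making of product at 2.76 h. By 8.00 h the dormant form holds 80.1% of the catalyst charged, against 16.9% free and 3.00% as catalyst intermediate.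

(Readings and results come from a simulation with constants of no real substance; noise was put on by code.)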